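**Retrosynthetic overview**

- C11'=C12' is cut by Horner–Wadsworth–Emmons olefination into C25 apo-aldehyde 19 and farnesyl phosphonate 21; C11=C12 by Wittig olefination into C15 phosphonium salt 17 and C10 dialdehyde 18; C7=C8 by Julia–Kocienski olefination into ring sulfone 13 and C5 aldehyde ester 14.
- The C6 stereocentre and the C4=C5 alkene arise together from the (S)-C4 allylic alcohol 6 by reductive 1,3-transposition (chirality transfer from C4 to C6); 6 comes from enone 5 by Corey–Bakshi–Shibata reduction.
- Ring A (the only ring, C1–C6) is formed first, in step 1, by Robinson annulation of keto ester 1 with ethyl vinyl ketone 2: C1–C2 by Michael addition, C5–C6 by aldol condensation.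
- Enabling feature: in ring A the quaternary gem-dimethyl carbon C1 sits next to C6, which carries chain carbon C7, so a C6 ketone bearing C7 as an ester can enolise only at C1; the C4=C5(Me) alkene is read as a C4 ketone with its α-methyl carbon C5, so C2–C5 is ethyl vinyl ketone, and the extra C4 oxygen is removed again in step 3.

Key step: step 1

Remark: carotenoid numbering is used throughout (ring A = C1–C6 with C1 the CMe2 carbon, C5 the methyl-bearing alkene carbon and C6 the stereocentre; chain C7–C15, then C15'–C1'); compounds 1, 2, 14, 18 and 20 are taken as commercial.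

**Route**

Step 1
Reactants: 1 ethyl 3-methyl-2-oxobutanoate; 2 pent-1-en-3-one (ethyl vinyl ketone)
Product: 5 ethyl 2,6,6-trimethyl-3-oxocyclohex-1-ene-1-carboxylate, via diketo ester 3 (not isolated), via ketol 4 (not isolated)
Conditions: 2 (1.2 equiv, slow addition), DBU (0.1 equiv), MeCN, 0 °C → rt; then TsOH·H2O (0.3 equiv), toluene, reflux, Dean–Stark (one pot)
Reagents that add atoms: none
Why: Base-catalysed Michael addition of the only enolisable position of 1 (tertiary C1, α to the C6 ketone) to the β-carbon C2 of 2 forms the quaternary C1–C2 bond, and after acidification the C5 enol of the ethyl ketone in 3 adds to the strongly electrophilic α-keto ester carbonyl C6 and ketol 4 loses water to the conjugated enone, which forms C5–C6. This is a Robinson annulation (Michael addition followed by aldol condensation), the closest precedents being annulations of α-branched carbonyl donors and 2-substituted 1,3-dicarbonyl compounds with vinyl ketones. Ring A closes by a 6-(enolendo)-exo-trig aldol addition. No stereocentre survives the step because C6 is trigonal in 5, so no facial control is needed here. The selectivities required are the donor site in the Michael step, secured because C1 carries the only α-hydrogen of 1, and the site of the aldol closure, secured because closure from C3 would give a four-membered ring and C6 is the most electrophilic carbonyl. The C4 ketone left by the step is the handle that later sets C6 and is then removed.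

Step 2
Reactants: 5 ethyl 2,6,6-trimethyl-3-oxocyclohex-1-ene-1-carboxylate
Product: 6 ethyl (3S)-3-hydroxy-2,6,6-trimethylcyclohex-1-ene-1-carboxylate
Conditions: (R)-2-methyl-CBS-oxazaborolidine (0.2 equiv), catecholborane (1.5 equiv), toluene, −78 °C
Reagents that add atoms: none
Why: Corey–Bakshi–Shibata reduction of the ketone only (the ester is inert), in which the tetrasubstituted alkene side (C5) acts as the large group and the C3 methylene as the small group, so the (R)-catalyst should deliver hydride to the face that gives the (S)-carbinol at C4.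

Step 3
Reactants: 6 ethyl (3S)-3-hydroxy-2,6,6-trimethylcyclohex-1-ene-1-carboxylate
Product: 10 ethyl (1R)-2,6,6-trimethylcyclohex-2-ene-1-carboxylate, via hydrazone adduct 7 (not isolated), via sulfonyl hydrazine 8 (not isolated), via allylic diazene 9 (not isolated)
Conditions: N′-(propan-2-ylidene)-2-nitrobenzenesulfonohydrazide, PPh3, diethyl azodicarboxylate, THF, 0 °C → rt; then CF3CH2OH/H2O (1:1), rt
Reagents that add atoms: none
Why: Mitsunobu displacement at C4 with inversion, hydrolysis of the hydrazone, loss of sulfinic acid and retro-ene loss of N2 from the allylic diazene (reductive 1,3-transposition of an allylic alcohol) should move the alkene to C4=C5 and deliver hydrogen suprafacially to C6 on the face opposite to the original hydroxyl, which sets (6R).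

Step 4
Reactants: 10 ethyl (1R)-2,6,6-trimethylcyclohex-2-ene-1-carboxylate
Product: 11 [(1R)-2,6,6-trimethylcyclohex-2-en-1-yl]methanol
Conditions: LiAlH4, Et2O, 0 °C
Reagents that add atoms: none
Why: Hydride reduction of the ester to the primary alcohol, which is not expected to epimerise the allylic α-stereocentre C6 because no enolate is formed.

Step 5
Reactants: 11 [(1R)-2,6,6-trimethylcyclohex-2-en-1-yl]methanol
Product: 12 1-phenyl-5-({[(1R)-2,6,6-trimethylcyclohex-2-en-1-yl]methyl}sulfanyl)-1H-tetrazole
Conditions: 1-phenyl-1H-tetrazole-5-thiol, PPh3, diisopropyl azodicarboxylate, THF, 0 °C → rt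
Reagents that add atoms: 1-phenyl-1H-tetrazole-5-thiol, Sc1nnnn1-c1ccccc1
Why: Mitsunobu thioetherification of the primary alcohol C7 by the acidic heteroaryl thiol, with C6 not involved.

Step 6
Reactants: 12 1-phenyl-5-({[(1R)-2,6,6-trimethylcyclohex-2-en-1-yl]methyl}sulfanyl)-1H-tetrazole
Product: 13 1-phenyl-5-({[(1R)-2,6,6-trimethylcyclohex-2-en-1-yl]methyl}sulfonyl)-1H-tetrazole
Conditions: H2O2 (30% aq.), (NH4)6Mo7O24·4H2O (cat.), EtOH, 0 °C → rt
Reagents that add atoms: hydrogen peroxide, OO
Why: Molybdate-catalysed oxidation of the sulfide to the sulfone, a reagent system that normally spares trisubstituted alkenes.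

Step 7
Reactants: 13 1-phenyl-5-({[(1R)-2,6,6-trimethylcyclohex-2-en-1-yl]methyl}sulfonyl)-1H-tetrazole; 14 ethyl (2E)-3-methyl-4-oxobut-2-enoate
Product: 15 ethyl (2E,4E)-3-methyl-5-[(1R)-2,6,6-trimethylcyclohex-2-en-1-yl]penta-2,4-dienoate
Conditions: KN(SiMe3)2, DME, −60 °C; then 14, −60 °C → rt
Reagents that add atoms: none
Why: Julia–Kocienski olefination (carbonyl addition of the C7 sulfonyl carbanion, Smiles rearrangement, loss of SO2 and tetrazolone) should form C7=C8 with E preference, keeps the 9E geometry of 14, and places the carbanion on C7 so that C6 carries no acidic hydrogen during the coupling.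

Step 8
Reactants: 15 ethyl (2E,4E)-3-methyl-5-[(1R)-2,6,6-trimethylcyclohex-2-en-1-yl]penta-2,4-dienoate
Product: 16 (2E,4E)-3-methyl-5-[(1R)-2,6,6-trimethylcyclohex-2-en-1-yl]penta-2,4-dien-1-ol
Conditions: iBu2AlH (2.2 equiv), CH2Cl2, −78 °C; aq. KNaC4H4O6 work-up
Reagents that add atoms: none
Why: 1,2-Reduction of the dienoate to the allylic alcohol by the aluminium hydride, without touching the alkenes.

Step 9
Reactants: 16 (2E,4E)-3-methyl-5-[(1R)-2,6,6-trimethylcyclohex-2-en-1-yl]penta-2,4-dien-1-ol
Product: 17 {(2E,4E)-3-methyl-5-[(1R)-2,6,6-trimethylcyclohex-2-en-1-yl]penta-2,4-dien-1-yl}triphenylphosphonium bromide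
Conditions: PPh3·HBr, MeOH, rt, dark
Reagents that add atoms: triphenylphosphine hydrobromide, Br.c1ccc(cc1)P(c1ccccc1)c1ccccc1
Why: Acid-mediated substitution of the primary allylic alcohol by PPh3 at C11 (allylic phosphonium salt formation as used for C15 end-group salts in carotenoid synthesis), which leaves C6 untouched.

Step 10
Reactants: 17 {(2E,4E)-3-methyl-5-[(1R)-2,6,6-trimethylcyclohex-2-en-1-yl]penta-2,4-dien-1-yl}triphenylphosphonium bromide; 18 (2E,4E,6E)-2,7-dimethylocta-2,4,6-trienedial
Product: 19 (2E,4E,6E,8E,10E,12E)-2,7,11-trimethyl-13-[(1R)-2,6,6-trimethylcyclohex-2-en-1-yl]trideca-2,4,6,8,10,12-hexaenal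
Conditions: 18 (2.5 equiv), NaOMe, MeOH/CH2Cl2, 0 °C → rt, dark, Ar; then n-heptane, 90 °C (Z→E)
Reagents that add atoms: none
Why: Wittig olefination at one aldehyde of the symmetrical dialdehyde (excess 18 should favour mono-olefination) forms C11=C12, and the sterically hindered 11Z isomer is expected to isomerise to E on heating.

Step 11
Reactants: 20 (2E,6E)-1-bromo-3,7,11-trimethyldodeca-2,6,10-triene (farnesyl bromide)
Product: 21 diethyl [(2E,6E)-3,7,11-trimethyldodeca-2,6,10-trien-1-yl]phosphonate
Conditions: P(OEt)3, neat, 120 °C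
Reagents that add atoms: triethyl phosphite, CCOP(OCC)OCC
Why: Michaelis–Arbuzov reaction of the primary allylic bromide, which should retain both E alkenes.

Step 12
Reactants: 19 (2E,4E,6E,8E,10E,12E)-2,7,11-trimethyl-13-[(1R)-2,6,6-trimethylcyclohex-2-en-1-yl]trideca-2,4,6,8,10,12-hexaenal; 21 diethyl [(2E,6E)-3,7,11-trimethyldodeca-2,6,10-trien-1-yl]phosphonate
Product: 22 (6R)-7',8'-dihydro-ε,ψ-carotene (α-zeacarotene, CNP0213990.1)
Conditions: 21, NaN(SiMe3)2, THF, −78 °C; then 19, −78 → 0 °C, dark, Ar; then n-heptane, 80 °C (Z→E), crystallisation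
Reagents that add atoms: none
Why: Horner–Wadsworth–Emmons olefination of the polyenal with the allylic phosphonate carbanion forms C11'=C12' with E preference, and any hindered 11'Z isomer should isomerise on heating to the all-E target.

**Compound list**

1 | ethyl 3-methyl-2-oxobutanoate | CCOC(=O)C(=O)C(C)C | starting material
2 | pent-1-en-3-one (ethyl vinyl ketone) | CCC(=O)C=C | starting material
3 | ethyl 3,3-dimethyl-2,6-dioxooctanoate | CCOC(=O)C(=O)C(C)(C)CCC(=O)CC | intermediate (not isolated)
4 | ethyl 1-hydroxy-2,6,6-trimethyl-3-oxocyclohexane-1-carboxylate (diastereomer mixture) | CCOC(=O)C1(O)C(C)C(=O)CCC1(C)C | intermediate (not isolated)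
5 | ethyl 2,6,6-trimethyl-3-oxocyclohex-1-ene-1-carboxylate | CCOC(=O)C1=C(C)C(=O)CCC1(C)C | intermediate
6 | ethyl (3S)-3-hydroxy-2,6,6-trimethylcyclohex-1-ene-1-carboxylate | CCOC(=O)C1=C(C)[C@@H](O)CCC1(C)C | intermediate
7 | ethyl (3R)-2,6,6-trimethyl-3-[1-(2-nitrobenzenesulfonyl)-2-(propan-2-ylidene)hydrazin-1-yl]cyclohex-1-ene-1-carboxylate | CCOC(=O)C1=C(C)[C@H](N(N=C(C)C)S(=O)(=O)c2ccccc2[N+](=O)[O-])CCC1(C)C | intermediate (not isolated)
8 | ethyl (3R)-3-[1-(2-nitrobenzenesulfonyl)hydrazin-1-yl]-2,6,6-trimethylcyclohex-1-ene-1-carboxylate | CCOC(=O)C1=C(C)[C@H](N(N)S(=O)(=O)c2ccccc2[N+](=O)[O-])CCC1(C)C | intermediate (not isolated)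
9 | ethyl (3R)-3-diazenyl-2,6,6-trimethylcyclohex-1-ene-1-carboxylate | CCOC(=O)C1=C(C)[C@H](N=N)CCC1(C)C | intermediate (not isolated)
10 | ethyl (1R)-2,6,6-trimethylcyclohex-2-ene-1-carboxylate | CCOC(=O)[C@H]1C(C)=CCCC1(C)C | intermediate
11 | [(1R)-2,6,6-trimethylcyclohex-2-en-1-yl]methanol | OC[C@H]1C(C)=CCCC1(C)C | intermediate
12 | 1-phenyl-5-({[(1R)-2,6,6-trimethylcyclohex-2-en-1-yl]methyl}sulfanyl)-1H-tetrazole | c1ccccc1-n1nnnc1SC[C@H]1C(C)=CCCC1(C)C | intermediate
13 | 1-phenyl-5-({[(1R)-2,6,6-trimethylcyclohex-2-en-1-yl]methyl}sulfonyl)-1H-tetrazole | c1ccccc1-n1nnnc1S(=O)(=O)C[C@H]1C(C)=CCCC1(C)C | intermediate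
14 | ethyl (2E)-3-methyl-4-oxobut-2-enoate | CCOC(=O)/C=C(\C)C=O | starting material
15 | ethyl (2E,4E)-3-methyl-5-[(1R)-2,6,6-trimethylcyclohex-2-en-1-yl]penta-2,4-dienoate | CCOC(=O)/C=C(C)/C=C/[C@H]1C(C)=CCCC1(C)C | intermediate
16 | (2E,4E)-3-methyl-5-[(1R)-2,6,6-trimethylcyclohex-2-en-1-yl]penta-2,4-dien-1-ol | OC/C=C(C)/C=C/[C@H]1C(C)=CCCC1(C)C | intermediate
17 | {(2E,4E)-3-methyl-5-[(1R)-2,6,6-trimethylcyclohex-2-en-1-yl]penta-2,4-dien-1-yl}triphenylphosphonium bromide | [Br-].c1ccccc1[P+](c1ccccc1)(c1ccccc1)C/C=C(C)/C=C/[C@H]1C(C)=CCCC1(C)C | intermediate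
18 | (2E,4E,6E)-2,7-dimethylocta-2,4,6-trienedial | O=C/C(C)=C/C=C/C=C(C)/C=O | starting material
19 | (2E,4E,6E,8E,10E,12E)-2,7,11-trimethyl-13-[(1R)-2,6,6-trimethylcyclohex-2-en-1-yl]trideca-2,4,6,8,10,12-hexaenal | O=C/C(C)=C/C=C/C=C(C)/C=C/C=C(C)/C=C/[C@H]1C(C)=CCCC1(C)C | intermediate
20 | (2E,6E)-1-bromo-3,7,11-trimethyldodeca-2,6,10-triene | CC(C)=CCC/C(C)=C/CC/C(C)=C/CBr | starting material
21 | diethyl [(2E,6E)-3,7,11-trimethyldodeca-2,6,10-trien-1-yl]phosphonate | CC(C)=CCC/C(C)=C/CC/C(C)=C/CP(=O)(OCC)OCC | intermediate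
22 | (6R)-7',8'-dihydro-ε,ψ-carotene (α-zeacarotene) | CC(C)=CCC/C(C)=C/CC/C(C)=C/C=C/C(C)=C/C=C/C=C(C)/C=C/C=C(C)/C=C/[C@H]1C(C)=CCCC1(C)C | target

**Step count**

Total steps: 12. Longest linear sequence: 11 steps (steps 1 to 10, then step 12); the farnesyl branch is step 11.

**Steps most likely to fail, with fallbacks**

Step 3. The Mitsunobu displacement at the C4 carbinol, which is flanked by the tetrasubstituted alkene and its C5 methyl group, may be slow, so that elimination to a diene or ionisation of the allylic system competes and the chirality transfer to C6 is eroded. The fallback sets out from 6, which is formylated (HCO2H, dicyclohexylcarbodiimide, 4-dimethylaminopyridine, CH2Cl2, 0 °C) to ethyl (3S)-3-(formyloxy)-2,6,6-trimethylcyclohex-1-ene-1-carboxylate F1. Treatment of this formate with Pd(OAc)2 and PBu3 in THF at rt to 50 °C should effect formate hydrogenolysis of the allylic ester. Zerovalent palladium ionises the formate with inversion, CO2 is lost, and the palladium hydride delivers hydrogen to the more substituted terminus C6 from the palladium-bearing face. This is the same face as in the diazene route, so the fallback comes back to the route at 10.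

Step 7. The sulfonyl carbanion may add in conjugate fashion to the doubly activated alkene of 14 in place of the aldehyde, or the E selectivity at C7=C8 may be poor. The fallback reverses the polarity of the coupling and sets out from 11. Oxidation with Dess–Martin periodinane (NaHCO3, CH2Cl2, 0 °C) should give (1R)-2,6,6-trimethylcyclohex-2-ene-1-carbaldehyde F2, which is used crude. A Horner–Wadsworth–Emmons reaction with the anion of triethyl 3-methyl-4-phosphonocrotonate (LiN(SiMe3)2, THF, −78 → 0 °C, short contact with base to limit epimerisation at C6) then comes back to the route at 15, bypassing 12 and 13.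

Step 1. Base-induced polymerisation of 2 may outrun Michael addition at the hindered tertiary carbon C1, or dehydration of ketol 4 may stall. The fallback sets out from 1, which is converted (Me3SiCl, NaI, Et3N, MeCN, rt) into ethyl 3-methyl-2-[(trimethylsilyl)oxy]but-2-enoate F3. A Mukaiyama–Michael addition of this silyl enol ether to 2 (TiCl4, CH2Cl2, −78 °C) should give diketo ester 3, which is now isolated. A separate aldol condensation (pyrrolidine, AcOH, toluene, 80 °C) comes back to the route at 5.

**Further compounds**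

F1 | step 3 | ethyl (3S)-3-(formyloxy)-2,6,6-trimethylcyclohex-1-ene-1-carboxylate | CCOC(=O)C1=C(C)[C@@H](OC=O)CCC1(C)C
F2 | step 7 | (1R)-2,6,6-trimethylcyclohex-2-ene-1-carbaldehyde | O=C[C@H]1C(C)=CCCC1(C)C
F3 | step 1 | ethyl 3-methyl-2-[(trimethylsilyl)oxy]but-2-enoate | CCOC(=O)C(O[Si](C)(C)C)=C(C)C
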